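## The problem

Compound 26 is a longipinane. Its cyclobutane (C4–C5–C11–C10) carries the three-carbon bridge C3–C2–C1 across C4/C11 on one face (ring B, with the C1 ketone and the C3 methyl). On the opposite face the four-carbon bridge C6–C7–C8–C9 spans C5/C10 (ring C, with the gem-dimethyl carbon and both ester carbons). Five of the seven stereocentres sit in the core (C3, C4, C5, C10, C11) and are interlocked: once the absolute sense of the cyclobutane, the side of the C10 methyl and the side of the C3 methyl are fixed, C11 and C5 follow from the bridging. C7 and C9 form an anti-1,3-diol. The two faces of ring C differ only in a remote C3 methyl versus the C1 oxygen, so the core cannot set these centres; one needs a reagent and the other 1,3-induction. The two angelates isomerise to tiglates under base, nucleophilic catalysis, radical conditions or prolonged heat and must come last. A C1 hydroxyl β to a C5 carbonyl invites retro-aldol opening of ring B, C1 and C5 cannot both be carbonyls (strained, non-enolisable 1,3-diketone), and peroxides or cations next to the four-membered ring must be avoided. The enabling feature is that ring B is a C3–C2–C1 unit joining the two α-carbons of a ketone at C5. With methyl on C3 and oxygen on C1 that unit is crotonaldehyde, and the 3,3-disubstituted cyclobutanone 7 is achiral, with a mirror plane through C5 and C10. One annulation can therefore form C3–C4 and C1–C11, close ring B and fix the core configuration.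

## Retrosynthesis

**26 ⇒ 25 ⇒ 24 ⇒ 21 + 22.** The C1 ketone is taken back to a silyl-protected carbinol and both ester C–O bonds are cut to diol 21 and angelic acid 22. The angelates go on as late as possible. The C1 oxygen stays silylated until after esterification so that the three secondary oxygens are never free together. The forward steps must acylate two neopentyl-type alcohols without Z-to-E isomerisation and then unmask and oxidise C1 under neutral conditions.

**21 ⇒ 20 ⇒ 19.** The C7–H bond is cut to the C7 ketone, with the free C9 hydroxyl of 20 as the directing group. This relays the one reagent-set centre (C9) to C7 and gives the anti-diol. An undirected reduction would have nothing in the core to choose a face.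

**19 ⇒ 18 ⇒ 17.** The C5–H bond is traced to a tertiary C5 hydroxyl through oxalate 18. That hydroxyl is the price of closing ring C by carbonyl addition. C5 can only bear C6 on the face that ring C occupies, so the forward deoxygenation has a single possible stereochemical outcome.

**17 ⇒ 16.** The C5–C6 bond is cut, opening ring C to bromo ketone 16. Intermolecular addition to C5 is blocked on both faces, by the C1/C3 substituents on one side and the C9 arm on the other. Delivering C6 on a tether from C9 solves both access and facial choice, and the tertiary bromide gives the C6 enolate regiospecifically.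

**16 ⇒ 15 ⇒ 12 + 13.** The C8–C9 bond is cut to aldehyde 12 and commercial 3-bromo-3-methylbutan-2-one 13. This brings in C6, C7, C8, both C6 methyls and the C7 oxygen in one step. The aldehyde faces are not differentiated by the substrate, so a chiral boron enolate must set C9.

**12 ⇒ 11 ⇒ 10.** The aldehyde is traced to a dimethyl acetal and the silyl ether to the free C1 hydroxyl. These are two functional-group steps and no skeletal change.

**10 ⇒ 7 + 8.** C3–C4 and C1–C11 are cut, removing ring B and every core stereocentre at once; what remains is achiral ketone 7 and crotonaldehyde 8. Cutting C5–C11 or a ring C bond instead would leave a chiral bicycle still to be made. The forward reaction must pick one enantiotopic α-carbon, bridge on the methyl side of C10 and place the C3 methyl toward C5.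

**7 ⇒ 5 ⇒ 4 ⇒ 2 ⇒ 1.** The ketone comes from an exocyclic methylene, the acetal from a nitrile and the C10 methyl from iodomethane, back to commercial nitrile 1. A dimethoxymethyl group is chosen for C9 instead of a silyloxymethyl group for two reasons. It is branched at the carbon attached to C10, so it differentiates the two faces better against methyl. It also already holds C9 at the aldehyde level.

## Roads not taken

**Alternative 1:** All three rings are cut back to acyclic (2E,6E)-farnesyl diphosphate A1. A class 1 sesquiterpene cyclase of the α-longipinene synthase type would ionise A1 and close the seven-, six- and four-membered rings in one active site to give α-longipinene A2. For the carbon skeleton this cannot be beaten: one step sets four of the five core stereocentres, and here it is clearly better than the chosen plan. Its weakness for 26 is that A2 is a hydrocarbon with one alkene. C1 can be reached by allylic oxidation, but C7 and C9 are unactivated methylenes flanked by quaternary carbons, and an anti-selective double hydroxylation there would need further oxygenases that accept this substrate. An enzyme giving the required enantiomeric series must also be available and expressed. Against the shorter skeleton synthesis the chosen plan sets the fact that all three oxygens arrive with the building blocks (8 for C1, 13 for C7, the acetal carbon for C9), so no C–H oxidation is needed.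

**Alternative 2:** C8 is excised, giving the copaane-type six-membered ketone A3. Me3SiCHN2 activated by AlMe3 would add to the C9 carbonyl of A3, and migration of the C7 methylene would insert C8 to give longipinan-9-one ketal A4. The migration preference (methylene over the quaternary C10) is sound and the reaction type is known, so the key step itself is safer than the proposed annulation. However, A3 is a tricycle with two three-carbon bridges on the cyclobutane. It is more strained than the target skeleton and no easier to make, so the core problem is moved, not solved. A4 also carries oxygen only at C9. C7 would need β-functionalisation of the ketone over several steps, with the same remote stereocontrol problem. The chosen plan builds the core in one step and its ring C closure brings the C7 and C9 oxygens together.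

**Alternative 3:** The cyclobutane bond C5–C11 is cut. Photolysis of α-diazo ketone A5 (a bicyclo[4.2.1]nonanone) would shift C5 from C1 to C11 with retention, and methanol would trap the ketene to give bicyclo[4.1.1]octane diester A6. Wolff ring contraction is one of the most dependable routes to strained cyclobutanes and is better precedented than the chosen key step. It also allows C7 and C9 to be oxygenated early in a less strained bicycle. Its cost is length: A5 needs a multistep synthesis with five stereocentres and a diazo transfer next to quaternary C10. A6 still lacks ring B and the C3 methyl, so a Dieckmann closure, decarboxylation and a stereocontrolled methyl introduction would follow, and the C11 configuration depends on how the ketene-derived enol is protonated. The chosen plan is less certain in its key step but far shorter, and its fallback uses only known reactions.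

Key step: step 5

Remark on numbering: longipinane numbering is used for all intermediates (C1 carbonyl carbon of 26, C2, C3 methyl-bearing, cyclobutane C4–C5–C11–C10, C6 gem-dimethyl, C7–C8–C9, C10 methyl-bearing). In this numbering 26 is (3R,4S,5S,7R,9R,10R,11R).

Assumption: (−)-Ipc2BCl is taken to deliver methyl-ketone enolates to the Re face of aldehydes; if the sense proves opposite, its enantiomer is used in step 8.

## Route

Step 1
Reactants: 1 3-methylidenecyclobutane-1-carbonitrile
Product: 2 1-methyl-3-methylidenecyclobutane-1-carbonitrile
Conditions: LiN(i-Pr)2, THF, −78 °C; MeI, −78 °C → rt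
Reagents that add atoms: iodomethane, CI
Why: Deprotonation α to the nitrile and SN2 methylation (nitrile α-alkylation) create the quaternary carbon that becomes C10; the ring is achiral, so no control is needed.

Step 2
Reactants: 2 1-methyl-3-methylidenecyclobutane-1-carbonitrile
Product: 4 1-methyl-3-methylidenecyclobutane-1-carbaldehyde, via aluminium aldimine 3 (not isolated)
Conditions: i-Bu2AlH, CH2Cl2, −78 °C; then 1 M HCl, 0 °C
Reagents that add atoms: water, O
Why: Partial reduction of a nitrile: hydride addition stops at the N-aluminio aldimine, which is hydrolysed on work-up; the aldehyde has no α-hydrogen and cannot enolise or self-condense.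

Step 3
Reactants: 4 1-methyl-3-methylidenecyclobutane-1-carbaldehyde
Product: 5 1-(dimethoxymethyl)-1-methyl-3-methylidenecyclobutane
Conditions: HC(OMe)3, MeOH, p-TsOH·H2O (cat.), rt
Reagents that add atoms: trimethyl orthoformate, COC(OC)OC
Why: Acid-catalysed acetalisation driven by the orthoformate; the acetal keeps C9 at the aldehyde level and is the α-branched group that will differentiate the two faces of the cyclobutanone.

Step 4
Reactants: 5 1-(dimethoxymethyl)-1-methyl-3-methylidenecyclobutane
Product: 7 3-(dimethoxymethyl)-3-methylcyclobutan-1-one, via spiro ozonide 6 (not isolated)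
Conditions: O3, CH2Cl2, −78 °C; then Me2S, −78 °C → rt
Reagents that add atoms: ozone, [O-][O+]=O
Why: Ozonolysis of the 1,1-disubstituted alkene with reductive work-up gives the ketone; the acetal is inert at −78 °C, and the product has a mirror plane through C5 and C10.

Step 5
Reactants: 7 3-(dimethoxymethyl)-3-methylcyclobutan-1-one; 8 (E)-but-2-enal
Product: 10 (1R,2S,4R,5R,7R)-7-(dimethoxymethyl)-2-hydroxy-4,7-dimethylbicyclo[3.1.1]heptan-6-one, via Michael adduct 9 (not isolated)
Conditions: (S)-2-[diphenyl(trimethylsilyloxy)methyl]pyrrolidine (20 mol%), PhCO2H (20 mol%), toluene, 0 °C → rt; 8 (3 equiv) added over 12 h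
Reagents that add atoms: none
Why: Proposed new method: the amine condenses with 8 to the E-iminium ion and, helped by the acid, with the unhindered strained ketone 7 to its enamine; C4 of the enamine adds to C3 of the iminium ion (Michael addition), hydrolysis gives 9, and the ketone is then engaged again as the enamine toward C11, which adds to the C1 aldehyde (intramolecular aldol) before hydrolysis releases 10 and the amine. The closest known reactions are the Stork α,α'-annulation of cyclic ketone enamines with enals, which uses a stoichiometric achiral amine, and the amine-catalysed desymmetrising Michael and aldol reactions of 3-substituted cyclobutanones; merging them on a cyclobutanone under iminium control has no precedent. Ring B closes by 6-exo-trig attack on the aldehyde carbon (enolexo with respect to the ring through C10, enolendo with respect to the ring through C5). C3 is set by the catalyst, whose diphenyl(silyloxy)methyl group shields one face of the s-trans E-iminium ion; iminium activation also secures 1,4- over 1,2-addition. C4 is set by approach of the iminium ion to the enamine face anti to the α-branched dimethoxymethyl group, which places the new chain cis to the ring methyl and turns C10 into a stereocentre. Which enantiotopic α-carbon reacts is decided by the relative topicity toward the catalyst-fixed C3: the arrangement with the C3 methyl on the C5 side avoids the C10 methyl in the bicycle, and any leakage appears as a separable diastereomer, not as the enantiomer. C11 can only bond cis to the C4 chain, and the C1 hydroxyl is expected on the C5 side but is inconsequential because C1 is oxidised later. Slow addition of 8 limits its self-condensation, and silylation in step 6 freezes the aldol equilibrium.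

Step 6
Reactants: 10 bicyclic hydroxy ketone
Product: 11 (1R,2S,4R,5R,7R)-2-(tert-butyldimethylsilyloxy)-7-(dimethoxymethyl)-4,7-dimethylbicyclo[3.1.1]heptan-6-one
Conditions: t-BuMe2SiCl, imidazole, 4-(dimethylamino)pyridine (cat.), DMF, rt → 40 °C
Reagents that add atoms: tert-butyldimethylsilyl chloride, CC(C)(C)[Si](C)(C)Cl
Why: Silylation of a secondary alcohol with the chloride and imidazole; silyl triflates are avoided because they activate dimethyl acetals, and capping O1 removes the retro-aldol path of the β-hydroxy ketone.

Step 7
Reactants: 11 silyl ether acetal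
Product: 12 C9 aldehyde, 2-(tert-butyldimethylsilyloxy)-4,6-dimethyl-7-oxobicyclo[3.1.1]heptane-6-carbaldehyde (core as in 10)
Conditions: pyridinium p-toluenesulfonate (cat.), acetone/H2O (10:1), 50 °C
Reagents that add atoms: water, O
Why: Mild acid-catalysed acetal hydrolysis; the hindered secondary silyl ether survives and the aldehyde, on quaternary C10, cannot epimerise.

Step 8
Reactants: 12 C9 aldehyde; 13 3-bromo-3-methylbutan-2-one
Product: 15 (9R)-aldol adduct 7-[(1R)-4-bromo-1-hydroxy-4-methyl-3-oxopentyl]-2-(tert-butyldimethylsilyloxy)-4,7-dimethylbicyclo[3.1.1]heptan-6-one, via enol borinate 14 (not isolated)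
Conditions: 13, (−)-Ipc2BCl, Et3N, Et2O, −78 → −40 °C; then 12, −78 → −20 °C; then H2NCH2CH2OH, Et2O, rt
Reagents that add atoms: none
Why: Boron-mediated aldol addition of a methyl ketone: 13 can enolise only on its methyl side, and the diisopinocampheyl enol borinate adds to the aldehyde through a cyclic transition state. C10 is flanked by two nearly identical ring carbons and gives no facial bias, so the isopinocampheyl ligands set C9 (Re-face attack, 9R); the minor C9 epimer is a separable diastereomer. The peroxide-free work-up spares the cyclobutanone from Baeyer–Villiger oxidation.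

Step 9
Reactants: 15 aldol adduct
Product: 16 C9 triethylsilyl ether of 15
Conditions: Et3SiOTf, 2,6-lutidine, CH2Cl2, −78 °C
Reagents that add atoms: triethylsilyl trifluoromethanesulfonate, CC[Si](CC)(CC)OS(=O)(=O)C(F)(F)F
Why: Standard silylation of a hindered secondary alcohol; it removes the proton that could quench the samarium enolate of step 10, and the bridgehead-flanked C5 ketone cannot enolise.

Step 10
Reactants: 16 bromo ketone
Product: 17 1-(tert-butyldimethylsilyloxy)-5-hydroxy-9-(triethylsilyloxy)longipinan-7-one
Conditions: SmI2 (2.5 equiv), THF, −78 °C; sat. aq. NH4Cl at −78 °C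
Reagents that add atoms: none
Why: Samarium diiodide intramolecular Reformatsky-type aldol: two-electron reduction of the tertiary α-bromo ketone gives the trivalent-samarium enolate regiospecifically at C6, which adds to the strained C5 ketone in a 7-(enolendo)-exo-trig closure of ring C. The tether from C9 allows attack only on the C5 face opposite ring B, so C5 is set by the ring system; the cold quench avoids retro-aldol.

Step 11
Reactants: 17 tricyclic hydroxy ketone
Product: 18 C5 methyl oxalate of 17
Conditions: ClC(O)CO2Me, pyridine, 4-(dimethylamino)pyridine (cat.), CH2Cl2, 0 °C → rt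
Reagents that add atoms: methyl chlorooxoacetate, COC(=O)C(=O)Cl
Why: Acylation of a tertiary alcohol with a small, very reactive acid chloride under amine base; no alkoxide is formed, so the β-hydroxy ketone does not undergo retro-aldol.

Step 12
Reactants: 18 oxalate
Product: 19 1-(tert-butyldimethylsilyloxy)-9-(triethylsilyloxy)longipinan-7-one
Conditions: Bu3SnH (5 equiv, 0.5 M), azobisisobutyronitrile (cat.), toluene, 80 °C
Reagents that add atoms: none
Why: Oxalate variant of the Barton–McCombie deoxygenation for tertiary alcohols: stannyl radical addition, C5–O scission and hydrogen transfer from the stannane to the tertiary radical. C6 is held on the ring C face, so hydrogen can enter only from outside and the C5 configuration is fixed; concentrated stannane is used to outrun rearrangement of the radical.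

Step 13
Reactants: 19 bis-silyl ether ketone
Product: 20 1-(tert-butyldimethylsilyloxy)-9-hydroxylongipinan-7-one
Conditions: pyridinium p-toluenesulfonate (cat.), MeOH, 0 °C → rt
Reagents that add atoms: none
Why: Selective acid-catalysed methanolysis of the more labile triethylsilyl ether; the hindered tert-butyldimethylsilyl ether at C1 stays.

Step 14
Reactants: 20 β-hydroxy ketone
Product: 21 1-(tert-butyldimethylsilyloxy)longipinane-7,9-diol (7R,9R; anti)
Conditions: Me4NBH(OAc)3, MeCN/AcOH (1:1), −30 °C
Reagents that add atoms: none
Why: Evans–Saksena reduction: the acetoxyborohydride bound to O9 delivers hydride intramolecularly to the same face of C7, so the new hydroxyl ends up trans to O9 (1,3-anti), which sets C7.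

Step 15
Reactants: 21 anti-diol; 22 angelic acid
Product: 24 1-(tert-butyldimethylsilyloxy)longipinane-7,9-diyl bis[(Z)-2-methylbut-2-enoate], via mixed anhydride 23 (not isolated)
Conditions: 22 (6 equiv), 2,4,6-Cl3C6H2COCl, Et3N, toluene, rt; then 21, 80 °C
Reagents that add atoms: none
Why: Yamaguchi esterification without a nucleophilic catalyst: the mixed anhydride is attacked at the less hindered angeloyl carbonyl by both neopentyl-type alcohols, and leaving out 4-(dimethylamino)pyridine limits Z-to-E isomerisation.

Step 16
Reactants: 24 silylated diangelate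
Product: 25 1-hydroxylongipinane-7,9-diyl bis[(Z)-2-methylbut-2-enoate]
Conditions: HF·pyridine, pyridine, THF, 0 °C → rt
Reagents that add atoms: none
Why: Fluoride-mediated cleavage of the silyl ether under buffered, non-basic conditions that leave the angelates and their geometry untouched.

Step 17
Reactants: 25 C1 alcohol
Product: 26 (3R,4S,5S,7R,9R,10R,11R)-1-oxolongipinane-7,9-diyl bis[(Z)-2-methylbut-2-enoate] (CNP0283599.1)
Conditions: Dess–Martin periodinane, CH2Cl2, rt
Reagents that add atoms: none
Why: Dess–Martin oxidation of a secondary alcohol under neutral conditions; C5 is now a methine, so the 1,3-dicarbonyl problem is gone, and the bridgehead C11 cannot epimerise.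

## Compound list

1 | 3-methylidenecyclobutane-1-carbonitrile | C=C1CC(C#N)C1 | starting material
2 | 1-methyl-3-methylidenecyclobutane-1-carbonitrile | C=C1CC(C)(C#N)C1 | intermediate
3 | N-(diisobutylalumanyl)-1-(1-methyl-3-methylidenecyclobutyl)methanimine | C=C1CC(C)(C=N[Al](CC(C)C)CC(C)C)C1 | intermediate (not isolated)
4 | 1-methyl-3-methylidenecyclobutane-1-carbaldehyde | C=C1CC(C)(C=O)C1 | intermediate
5 | 1-(dimethoxymethyl)-1-methyl-3-methylidenecyclobutane | C=C1CC(C)(C(OC)OC)C1 | intermediate
6 | 2-(dimethoxymethyl)-2-methyl-5,7,8-trioxaspiro[3.4]octane | COC(OC)C1(C)CC2(C1)OCOO2 | intermediate (not isolated)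
7 | 3-(dimethoxymethyl)-3-methylcyclobutan-1-one | COC(OC)C1(C)CC(=O)C1 | intermediate
8 | (E)-but-2-enal (crotonaldehyde) | C/C=C/C=O | starting material
9 | (3R)-3-[2-(dimethoxymethyl)-2-methyl-4-oxocyclobutyl]butanal, side chain cis to the ring methyl | COC(OC)[C@@]1(C)CC(=O)[C@@H]1[C@H](C)CC=O | intermediate (not isolated)
10 | (1R,2S,4R,5R,7R)-7-(dimethoxymethyl)-2-hydroxy-4,7-dimethylbicyclo[3.1.1]heptan-6-one | COC(OC)[C@]1(C)[C@@H]2C(=O)[C@H]1[C@@H](O)C[C@H]2C | intermediate
11 | (1R,2S,4R,5R,7R)-2-(tert-butyldimethylsilyloxy)-7-(dimethoxymethyl)-4,7-dimethylbicyclo[3.1.1]heptan-6-one | COC(OC)[C@]1(C)[C@@H]2C(=O)[C@H]1[C@@H](O[Si](C)(C)C(C)(C)C)C[C@H]2C | intermediate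
12 | 2-(tert-butyldimethylsilyloxy)-4,6-dimethyl-7-oxobicyclo[3.1.1]heptane-6-carbaldehyde (core as in 10) | O=C[C@]1(C)[C@@H]2C(=O)[C@H]1[C@@H](O[Si](C)(C)C(C)(C)C)C[C@H]2C | intermediate
13 | 3-bromo-3-methylbutan-2-one | CC(=O)C(C)(C)Br | starting material
14 | 3-bromo-3-methylbut-1-en-2-yl diisopinocampheylborinate [from (−)-Ipc2BCl] | C=C(OB([C@@H]1C[C@@H]2C[C@H]([C@H]1C)C2(C)C)[C@@H]1C[C@@H]2C[C@H]([C@H]1C)C2(C)C)C(C)(C)Br | intermediate (not isolated)
15 | 7-[(1R)-4-bromo-1-hydroxy-4-methyl-3-oxopentyl]-2-(tert-butyldimethylsilyloxy)-4,7-dimethylbicyclo[3.1.1]heptan-6-one (core as in 10) | CC(C)(Br)C(=O)C[C@@H](O)[C@]1(C)[C@@H]2C(=O)[C@H]1[C@@H](O[Si](C)(C)C(C)(C)C)C[C@H]2C | intermediate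
16 | 7-[(1R)-4-bromo-4-methyl-3-oxo-1-(triethylsilyloxy)pentyl]-2-(tert-butyldimethylsilyloxy)-4,7-dimethylbicyclo[3.1.1]heptan-6-one (core as in 10) | CC(C)(Br)C(=O)C[C@@H](O[Si](CC)(CC)CC)[C@]1(C)[C@@H]2C(=O)[C@H]1[C@@H](O[Si](C)(C)C(C)(C)C)C[C@H]2C | intermediate
17 | 1-(tert-butyldimethylsilyloxy)-5-hydroxy-9-(triethylsilyloxy)longipinan-7-one (core as in 26) | O=C1C[C@@H](O[Si](CC)(CC)CC)[C@]2(C)[C@@H]3[C@@](O)([C@H]2[C@@H](O[Si](C)(C)C(C)(C)C)C[C@H]3C)C1(C)C | intermediate
18 | methyl [1-(tert-butyldimethylsilyloxy)-7-oxo-9-(triethylsilyloxy)longipinan-5-yl] oxalate | O=C1C[C@@H](O[Si](CC)(CC)CC)[C@]2(C)[C@@H]3[C@@](OC(=O)C(=O)OC)([C@H]2[C@@H](O[Si](C)(C)C(C)(C)C)C[C@H]3C)C1(C)C | intermediate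
19 | 1-(tert-butyldimethylsilyloxy)-9-(triethylsilyloxy)longipinan-7-one | O=C1C[C@@H](O[Si](CC)(CC)CC)[C@]2(C)[C@@H]3[C@@H]([C@H]2[C@@H](O[Si](C)(C)C(C)(C)C)C[C@H]3C)C1(C)C | intermediate
20 | 1-(tert-butyldimethylsilyloxy)-9-hydroxylongipinan-7-one | O=C1C[C@@H](O)[C@]2(C)[C@@H]3[C@@H]([C@H]2[C@@H](O[Si](C)(C)C(C)(C)C)C[C@H]3C)C1(C)C | intermediate
21 | 1-(tert-butyldimethylsilyloxy)longipinane-7,9-diol (7R,9R) | O[C@@H]1C[C@@H](O)[C@]2(C)[C@@H]3[C@@H]([C@H]2[C@@H](O[Si](C)(C)C(C)(C)C)C[C@H]3C)C1(C)C | intermediate
22 | angelic acid, (Z)-2-methylbut-2-enoic acid | C/C=C(/C)C(=O)O | starting material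
23 | (Z)-2-methylbut-2-enoic 2,4,6-trichlorobenzoic anhydride | C/C=C(/C)C(=O)OC(=O)c1c(Cl)cc(Cl)cc1Cl | intermediate (not isolated)
24 | 1-(tert-butyldimethylsilyloxy)longipinane-7,9-diyl bis[(Z)-2-methylbut-2-enoate] | C/C=C(/C)C(=O)O[C@@H]1C[C@@H](OC(=O)/C(C)=C\C)[C@]2(C)[C@@H]3[C@@H]([C@H]2[C@@H](O[Si](C)(C)C(C)(C)C)C[C@H]3C)C1(C)C | intermediate
25 | 1-hydroxylongipinane-7,9-diyl bis[(Z)-2-methylbut-2-enoate] | C/C=C(/C)C(=O)O[C@@H]1C[C@@H](OC(=O)/C(C)=C\C)[C@]2(C)[C@@H]3[C@@H]([C@H]2[C@@H](O)C[C@H]3C)C1(C)C | intermediate
26 | (3R,4S,5S,7R,9R,10R,11R)-1-oxolongipinane-7,9-diyl bis[(Z)-2-methylbut-2-enoate] (CNP0283599.1) | C/C=C(/C)C(=O)O[C@@H]1C[C@@H](OC(=O)/C(C)=C\C)[C@]2(C)[C@@H]3[C@@H]([C@H]2C(=O)C[C@H]3C)C1(C)C | target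

## Step count and least certain steps

Total: 17 steps. Longest linear sequence: 17 steps (1 → 26); 8, 13 and 22 enter as purchased materials.

**Step 5 (key step, proposed new method).** The most likely failure is that the hindered secondary amine does not convert the cyclobutanone into its enamine fast enough. The iminium ion would then be consumed by crotonaldehyde dienamine (self-condensation). Behind this lie incomplete facial or topicity selection and an aldol equilibrium that the added strain of the bicycle may leave close to balance.

Fallback, from 7: enantioselective deprotonation with a chiral lithium amide (lithium bis(1-phenylethyl)amide, antipode chosen for the C4 side, Me3SiCl in situ, THF, −100 °C) would give silyl enol ether F1 with the double bond toward C4. An organocatalytic Mukaiyama–Michael addition of F1 to 8 under a chiral imidazolidinone salt (second-generation type, antipode matching the C3 configuration) would give 9, now isolated. A separate amine-mediated intramolecular aldol addition (pyrrolidinium acetate) would close ring B and return to the route at 10.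

**Step 8.** The enol borinate of an α'-bromo ketone can lose bromide (oxyallyl or Favorskii-type ionisation) before it meets the hindered aldehyde. Facial selection at C9 also rests on the reagent alone and may be only moderate, although the minor epimer is removable as a diastereomer.

Fallback, from 12: the same boron aldol is run with the dienol borinate of 3-methylbut-3-en-2-one [(−)-Ipc2BCl, Et3N], giving hydroxy enone F2. Silylation (Et3SiOTf, 2,6-lutidine) gives triethylsilyl ether F3. Conjugate hydride delivery with [(Ph3P)CuH]6 then generates the C6 enolate without any bromide and closes ring C by reductive aldol cyclisation, returning to the route at 17.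

**Step 12.** The tertiary cyclobutyl radical at C5 sits next to the C7 carbonyl. A 1,2-acyl shift or β-scission of a cyclobutane bond may compete with hydrogen transfer, and formation of the oxalate on the crowded tertiary alcohol in step 11 may be slow.

Fallback, from 17: the radical is generated only after the carbonyl is gone.
- Methanolysis of the triethylsilyl ether (pyridinium p-toluenesulfonate, MeOH) gives diol ketone F4.
- Reduction with Me4NBH(OAc)3, directed by O9, gives triol F5.
- The two secondary hydroxyls are silylated (Et3SiCl, imidazole) to bis(triethylsilyl) ether F6.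
- The tertiary alkoxide (KH) is converted with CS2 and MeI into xanthate F7. Chugaev elimination is impossible because every β-hydrogen is at a bridgehead.
- Barton–McCombie reduction (Bu3SnH, azobisisobutyronitrile) gives deoxygenated bis(triethylsilyl) ether F8.
- Methanolysis of both triethylsilyl ethers returns to the route at 21.

**Step 15.** Acylation of two neopentyl-type alcohols needs prolonged heating, during which the angeloyl groups may isomerise to tiglates or the second esterification may stall.

Fallback, from 21: both hydroxyls are acylated with 2-[bis(2,2,2-trifluoroethoxy)phosphoryl]propanoyl chloride (pyridine) to bis(phosphonopropanoate) F9. A double Still–Gennari olefination with acetaldehyde [KN(SiMe3)2, 18-crown-6, THF, −78 °C] builds both (Z)-2-methylbut-2-enoates on the molecule and returns to the route at 24.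

## Further compounds

F1 | step 5 | 3-(dimethoxymethyl)-3-methyl-1-(trimethylsilyloxy)cyclobut-1-ene (single enantiomer, double bond toward C4) | COC(OC)[C@@]1(C)CC(O[Si](C)(C)C)=C1
F2 | step 8 | 2-(tert-butyldimethylsilyloxy)-7-[(1R)-1-hydroxy-4-methyl-3-oxopent-4-enyl]-4,7-dimethylbicyclo[3.1.1]heptan-6-one (core as in 10) | C=C(C)C(=O)C[C@@H](O)[C@]1(C)[C@@H]2C(=O)[C@H]1[C@@H](O[Si](C)(C)C(C)(C)C)C[C@H]2C
F3 | step 8 | C9 triethylsilyl ether of F2 | C=C(C)C(=O)C[C@@H](O[Si](CC)(CC)CC)[C@]1(C)[C@@H]2C(=O)[C@H]1[C@@H](O[Si](C)(C)C(C)(C)C)C[C@H]2C
F4 | step 12 | 1-(tert-butyldimethylsilyloxy)-5,9-dihydroxylongipinan-7-one | O=C1C[C@@H](O)[C@]2(C)[C@@H]3[C@@](O)([C@H]2[C@@H](O[Si](C)(C)C(C)(C)C)C[C@H]3C)C1(C)C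
F5 | step 12 | 1-(tert-butyldimethylsilyloxy)longipinane-5,7,9-triol | O[C@@H]1C[C@@H](O)[C@]2(C)[C@@H]3[C@@](O)([C@H]2[C@@H](O[Si](C)(C)C(C)(C)C)C[C@H]3C)C1(C)C
F6 | step 12 | 1-(tert-butyldimethylsilyloxy)-7,9-bis(triethylsilyloxy)longipinan-5-ol | CC[Si](CC)(CC)O[C@@H]1C[C@@H](O[Si](CC)(CC)CC)[C@]2(C)[C@@H]3[C@@](O)([C@H]2[C@@H](O[Si](C)(C)C(C)(C)C)C[C@H]3C)C1(C)C
F7 | step 12 | O-[1-(tert-butyldimethylsilyloxy)-7,9-bis(triethylsilyloxy)longipinan-5-yl] S-methyl carbonodithioate | CC[Si](CC)(CC)O[C@@H]1C[C@@H](O[Si](CC)(CC)CC)[C@]2(C)[C@@H]3[C@@](OC(=S)SC)([C@H]2[C@@H](O[Si](C)(C)C(C)(C)C)C[C@H]3C)C1(C)C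
F8 | step 12 | 1-(tert-butyldimethylsilyloxy)-7,9-bis(triethylsilyloxy)longipinane | CC[Si](CC)(CC)O[C@@H]1C[C@@H](O[Si](CC)(CC)CC)[C@]2(C)[C@@H]3[C@@H]([C@H]2[C@@H](O[Si](C)(C)C(C)(C)C)C[C@H]3C)C1(C)C
F9 | step 15 | 1-(tert-butyldimethylsilyloxy)longipinane-7,9-diyl bis{2-[bis(2,2,2-trifluoroethoxy)phosphoryl]propanoate} (epimers at the phosphonate α-carbons) | CC(P(=O)(OCC(F)(F)F)OCC(F)(F)F)C(=O)O[C@@H]1C[C@@H](OC(=O)C(C)P(=O)(OCC(F)(F)F)OCC(F)(F)F)[C@]2(C)[C@@H]3[C@@H]([C@H]2[C@@H](O[Si](C)(C)C(C)(C)C)C[C@H]3C)C1(C)C
A1 | alternative 1 | (2E,6E)-farnesyl diphosphate | CC(C)=CCC/C(C)=C/CC/C(C)=C/COP(=O)(O)OP(=O)(O)O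
A2 | alternative 1 | α-longipinene (enantiomeric series of 26) | C1CC[C@]2(C)[C@@H]3[C@@H]([C@H]2CC=C3C)C1(C)C
A3 | alternative 2 | 8-nor-longipinan-9-one 1-ethylene ketal (copaane-type lower homologue) | C1C(=O)[C@]2(C)[C@@H]3[C@@H]([C@H]2C4(OCCO4)C[C@H]3C)C1(C)C
A4 | alternative 2 | longipinan-9-one 1-ethylene ketal | C1CC(=O)[C@]2(C)[C@@H]3[C@@H]([C@H]2C4(OCCO4)C[C@H]3C)C1(C)C
A5 | alternative 3 | α-diazo ketone of the bicyclo[4.2.1]nonanone series (diazo at C11, carbonyl C1) | CC(C)(C)[Si](C)(C)O[C@@H]1C[C@@H](O[Si](C)(C)C(C)(C)C)[C@]2(C)[C@@H](CCC(=O)OC)[C@@H](C(=O)C2=[N+]=[N-])C1(C)C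
A6 | alternative 3 | bicyclo[4.1.1]octane diester | CC(C)(C)[Si](C)(C)O[C@@H]1C[C@@H](O[Si](C)(C)C(C)(C)C)[C@]2(C)[C@@H](CCC(=O)OC)[C@@H]([C@H]2C(=O)OC)C1(C)C
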